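**Retrosynthetic overview**
1. Late disconnections: the C5 angelate (esterification), the C2 enone (from a propargylic pivalate, Meyer–Schuster type), the 6,12-lactone with its exo-methylene (from a C7 acrylate side chain; C7–C11 by alkylation of a C8 silyl enol ether, C8–OH by ketone reduction) and C1–C2 (acetylide addition to a C1 ketone).
2. The carbocycle C1–C10–C9–C8–C7–C6–C5 is made from the five-membered oxolane (O, C1, C5, C6, C7) by a Claisen ring expansion: C9–C10 forms, C7–O breaks, the ring O becomes the C1 ketone, C7=C8 appears as a silyl enol ether and C10 is set.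
3. The oxolane is D-arabinono-1,4-lactone: sugar C1–C5 become C1, C5, C6, C7, C8; O2 and O3 remain as the C5 and C6 oxygens; C9 comes from MeMgBr, C10/C14 from 1,1-dibromoethane.
4. Enabling feature: in the seven-membered ring, C1 (carbinol from a ketone) and C8 (oxygenated) flank the C10–C9 bond while C7 bears no oxygen, i.e. the γ,δ-unsaturated ketone retron C1(=O)–C10–C9–C8(OR)=C7; next to it C5/C6 are a trans-diol of arabino configuration.
5. Ring order: oxolane (chiral pool) → cycloheptene (key step) → γ-lactone (last).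

Key step: step 7

Remark (numbering): seven-membered-ring compounds use the skeleton numbering of the target: ring C1, C5, C6, C7, C8, C9, C10; C2–C4 and C15 are the side chain on C1, C14 the methyl on C10, C11–C13 the lactone carbons on C7. β is the ring face carrying the C7–C11 bond, α the other face. Compounds 1–7 use sugar numbering (sugar C1, C2, C3, C4, C5 = later C1, C5, C6, C7, C8).
Remark (assumption): (S)-but-3-yn-2-ol is chosen only to give single diastereomers; its stereocentre (C4) is erased in step 17, so the (R) or racemic alcohol would serve equally.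

**Step 1**
Reactants: 1 D-arabinono-1,4-lactone
Product: 2 2,3,5-tri-O-(triethylsilyl)-D-arabinono-1,4-lactone
Conditions: TESCl, imidazole, DMF, 0 °C to rt
Reagents that add atoms: chlorotriethylsilane, CC[Si](Cl)(CC)CC
Why: Silyl ether formation on all three hydroxyls; no stereocentre is touched, so sugar C2, C3, C4 (later C5, C6, C7) keep the D-arabino configuration.

**Step 2**
Reactants: 2 2,3,5-tri-O-(triethylsilyl)-D-arabinono-1,4-lactone
Product: 3 2,3-di-O-(triethylsilyl)-D-arabinono-1,4-lactone with C5 as the aldehyde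
Conditions: (COCl)2, DMSO, CH2Cl2, −78 to −30 °C; Et3N, −78 to 0 °C
Reagents that add atoms: none
Why: Swern oxidation run directly on the silyl ether: only the unhindered primary TES ether exchanges with the chlorosulfonium salt, so C5 becomes the aldehyde while the secondary TES ethers stay.

**Step 3**
Reactants: 3 the C5 aldehyde
Product: 4 6-deoxy-2,3-di-O-(triethylsilyl)hexono-1,4-lactone (D-arabino at C2–C4, C5 carbinol as an epimer mixture)
Conditions: MeMgBr, THF/Et2O, −78 °C
Reagents that add atoms: methylmagnesium bromide, C[Mg]Br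
Why: Grignard 1,2-addition to the aldehyde, which is far more electrophilic than the lactone at −78 °C; the new carbinol centre forms unselectively and is erased in step 4.

**Step 4**
Reactants: 4 the C5 carbinol mixture
Product: 5 6-deoxy-2,3-di-O-(triethylsilyl)-D-arabino-hex-5-ulosono-1,4-lactone (methyl ketone)
Conditions: Dess–Martin periodinane, CH2Cl2, rt
Reagents that add atoms: none
Why: Dess–Martin oxidation converges both carbinol epimers on one methyl ketone; the adjacent ring stereocentre already has the more stable trans relation to the C3 silyloxy group.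

**Step 5**
Reactants: 5 the methyl ketone
Product: 6 5-O-(tert-butyldimethylsilyl)-6-deoxy-2,3-di-O-(triethylsilyl)-D-arabino-hex-5-enono-1,4-lactone (TBS enol ether, CH2= terminus)
Conditions: LiHMDS, THF, −78 °C; TBSOTf
Reagents that add atoms: tert-butyldimethylsilyl triflate, CC(C)(C)[Si](C)(C)OS(=O)(=O)C(F)(F)F
Why: Kinetic deprotonation of the methyl group and O-silylation (silyl enol ether formation) masks the ketone so that step 6 can address the lactone, and creates the oxygenated allyl terminus C8=C9.

**Step 6**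
Reactants: 6 the TBS enol ether lactone
Product: 7 (2Z)-2-ethylidene-5-[1-(tert-butyldimethylsilyloxy)ethenyl]-3,4-bis(triethylsilyloxy)oxolane (D-arabino: 3-OTES cis to the 5-substituent, 4-OTES trans to both; ethylidene methyl syn to the ring oxygen)
Conditions: CH3CHBr2, TiCl4, Zn, TMEDA, PbCl2 (cat.), THF, 0 °C to rt; basic alumina filtration
Reagents that add atoms: 1,1-dibromoethane, CC(Br)Br
Why: Takai–Utimoto alkylidenation of the lactone carbonyl; the usual Z course (alkyl syn to the ring oxygen, away from the substituted C3) fixes the enol ether geometry that later decides C10.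

**Step 7**
Reactants: 7 the (Z)-2-ethylidene-5-(siloxyvinyl)oxolane
Product: 8 (2S,6R,7S)-4-(tert-butyldimethylsilyloxy)-2-methyl-6,7-bis(triethylsilyloxy)cyclohept-4-en-1-one (skeleton numbering: C1 ketone, 10α-Me, C7=C8 enol ether, 6α-OTES, 5β-OTES)
Conditions: o-xylene, N,O-bis(trimethylsilyl)acetamide (5 mol %), base-washed sealed tube, 180 °C
Reagents that add atoms: none
Why: Thermal [3,3]-sigmatropic (Claisen) rearrangement of the allyl vinyl ether C10=C1–O–C7–C8=C9 built into the oxolane: the C9–C10 σ-bond forms as C7–O breaks, the ring oxygen becomes the C1 ketone and the C7=C8 silyl enol ether appears, so the five-membered heterocycle becomes the seven-membered carbocycle. The closest known reaction type is the Claisen ring expansion of 2-alkylidene-5-vinyltetrahydrofurans to cyclohept-4-enones (and of the homologous tetrahydropyrans to cyclooctenones). The seven-membered ring is closed by C9–C10 bond formation in a concerted pericyclic mode, suprafacial on both π-components, through a bridged six-centre transition state in which C5–C6 span its 1,3-positions, so only the topology giving the cis ring alkene C7=C8 is possible. C10 is the only new stereocentre: the C7 configuration (sugar C4, siloxyvinyl on the β-face) forces C9 onto the β-face of the exocyclic enol ether, and the Z geometry (methyl syn to the ring oxygen) then places C14 on the α-face; C5 and C6 are untouched and C7 becomes sp2. The step needs a single enol ether geometry and no acid-induced migration of the exocyclic double bond or desilylation; step 6 secures the first, the silylating acid scavenger and base-washed glass the second, and the siloxy group on the central allyl carbon is expected to slow but not divert the rearrangement.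

**Step 8**
Reactants: 9 (S)-but-3-yn-2-ol
Product: 10 (S)-but-3-yn-2-yl pivalate
Conditions: PivCl, pyridine, DMAP (cat.), CH2Cl2, 0 °C to rt
Reagents that add atoms: pivaloyl chloride, CC(C)(C)C(=O)Cl
Why: Acylation of the secondary alcohol gives a base-stable propargylic ester (no α-hydrogens) that serves as the masked (E)-enone; the stereocentre is untouched.

**Step 9**
Reactants: 8 the cycloheptenone; 10 (S)-but-3-yn-2-yl pivalate
Product: 12 C1 tertiary propargylic alcohol (1α-OH; 1β-[(3S)-3-pivaloyloxybut-1-ynyl]; 10α-Me; 5β-OTES; 6α-OTES; C7=C8 TBS enol ether), via lithium acetylide 11 (not isolated)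
Conditions: 10, LDA, THF, −78 °C; then 8, −78 °C; aqueous work-up
Reagents that add atoms: none
Why: Acetylide 1,2-addition to the only ketone: in the chair of the cyclohept-4-enone with the C5 and C6 silyloxy groups equatorial the axial 10α-methyl blocks the α-face and the β-face meets only hydrogens, while in the other chair both faces are shielded by axial silyloxy groups, so the small linear nucleophile should enter from the β-face and give the 1α-hydroxy-1β-alkynyl centre.

**Step 10**
Reactants: 12 the C1 propargylic alcohol with C7=C8 enol ether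
Product: 13 C8 ketone with 7β-CH2CO2tBu (1α-OH, 1β-alkynyl, 10α-Me, 5β-OTES, 6α-OTES)
Conditions: BrCH2CO2tBu, fac-Ir(ppy)3 (1 mol %), 2,6-lutidine, MeCN, blue LEDs, rt; aqueous work-up
Reagents that add atoms: tert-butyl bromoacetate, CC(C)(C)OC(=O)CBr
Why: Visible-light photoredox α-alkylation of a silyl enol ether with an α-bromo ester (radical addition at C7, oxidation of the α-siloxy radical, loss of silyl): the radical adds anti to the 6α-silyloxy group, and this trans arrangement is also the more stable one at the epimerisable C7, so the side chain is β; the neutral conditions avoid β-elimination of the C6 silyloxy group.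

**Step 11**
Reactants: 13 the C8 ketone
Product: 14 8β-alcohol (7β-CH2CO2tBu, 1α-OH, 1β-alkynyl, 10α-Me, 5β-OTES, 6α-OTES)
Conditions: L-Selectride, THF, −78 °C
Reagents that add atoms: none
Why: Ketone reduction with a bulky trialkylborohydride: hydride reaches C8 from the α-face, anti to the adjacent β side chain (the usual cis-selective reduction of 2-substituted cycloalkanones), giving the 8β-alcohol; the tert-butyl ester is too hindered to lactonise onto this cis hydroxyl.

**Step 12**
Reactants: 14 the 8β-alcohol
Product: 15 8β-OTIPS ether (otherwise as 14)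
Conditions: TIPSOTf, 2,6-lutidine, CH2Cl2, −78 to −20 °C
Reagents that add atoms: triisopropylsilyl triflate, CC(C)[Si](C(C)C)(C(C)C)OS(=O)(=O)C(F)(F)F
Why: Silyl ether formation on the secondary C8–OH (the tertiary C1–OH is too hindered for TIPS) blocks the cis hydroxyl that could otherwise compete for the lactone; no stereocentre changes.

**Step 13**
Reactants: 15 the 8β-OTIPS tert-butyl ester
Product: 18 C7 acrylate: 7β-[1-(tert-butoxycarbonyl)ethenyl] compound (8β-OTIPS; 1α-OH; 5β-OTES; 6α-OTES), via Mannich base 16 (not isolated), via ammonium iodide 17 (not isolated)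
Conditions: LDA (2.5 equiv), THF, −78 °C; Eschenmoser's salt, −78 °C to rt; MeI, MeOH, rt; NaHCO3 (aq)
Reagents that add atoms: N,N-dimethylmethyleneiminium iodide (Eschenmoser's salt), C=[N+](C)C.[I-]
Why: Mannich reaction of the ester enolate with Eschenmoser's salt, then quaternisation and E1cB (Hofmann-type) elimination give the α-methylene ester; the transient C11 stereocentre is lost and no acidic or electrophilic site competes (the C1 alkoxide is inert, the pivalate has no α-hydrogens).

**Step 14**
Reactants: 18 the C7 acrylate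
Product: 20 α-methylene-γ-lactone diol (6α,12-lactone trans-fused; 8β-OTIPS; free 1α-OH and 5β-OH; 1β-alkynyl pivalate), via hydroxy acid 19 (not isolated)
Conditions: TFA/CH2Cl2/H2O (20:80:2), 0 °C to rt
Reagents that add atoms: none
Why: Acidolysis of the two secondary TES ethers and the tert-butyl ester, then acid-catalysed lactonisation: the five-membered lactone onto the 6α-OH (trans to C11, as in the target) is preferred over a bridged six-membered lactone onto C5–OH, and the TIPS ether keeps the cis C8 oxygen out of play; no stereocentre changes.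

**Step 15**
Reactants: 20 the α-methylene lactone diol
Product: 21 5β-angelate (1α-OH free, 8β-OTIPS, 1β-alkynyl pivalate)
Conditions: angelic acid, 2,4,6-trichlorobenzoyl chloride, Et3N, toluene, rt; then 20, 80 °C
Reagents that add atoms: angelic acid, C/C=C(/C)C(=O)O
Why: Mixed-anhydride (Yamaguchi-type) esterification: only the secondary C5–OH reacts, the tertiary C1–OH is inert, and the trichlorobenzoyl mixed anhydride without DMAP keeps the Z (angelate) geometry.

**Step 16**
Reactants: 21 the 5β-angelate
Product: 22 1α-OTES ether of 21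
Conditions: TESOTf, 2,6-lutidine, CH2Cl2, −40 to 0 °C
Reagents that add atoms: triethylsilyl triflate, CC[Si](CC)(CC)OS(=O)(=O)C(F)(F)F
Why: Silylation of the tertiary propargylic alcohol with a silyl triflate, so that no free hydroxyl can add to the allene or enone generated in step 17.

**Step 17**
Reactants: 22 the fully protected propargylic pivalate
Product: 23 (E)-enone: 1β-[(E)-but-2-enoyl] compound (1α-OTES, 5β-angelate, 8β-OTIPS, α-methylene lactone)
Conditions: Ph3PAuNTf2 (2 mol %), 2-butanone/H2O, rt
Reagents that add atoms: none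
Why: Gold(I)-catalysed 1,3-acyloxy shift of the propargylic pivalate to the allenyl pivalate and its hydrolysis (Meyer–Schuster-type rearrangement) place the carbonyl at C2 and give the thermodynamic E alkene; the C4 stereocentre is erased.

**Step 18**
Reactants: 23 the bis-silyl ether of the target
Product: 24 CNP0206014.2 (target)
Conditions: HF·pyridine, pyridine, THF, 0 °C to rt
Reagents that add atoms: none
Why: Fluoride-mediated desilylation of the tertiary TES and secondary TIPS ethers under buffered, non-basic conditions leaves the enone, the α-methylene lactone and the angelate untouched; no stereocentre changes.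

**Compound list**
1 | D-arabinono-1,4-lactone, (3S,4S,5R)-3,4-dihydroxy-5-(hydroxymethyl)oxolan-2-one | OC[C@H]1OC(=O)[C@@H](O)[C@@H]1O | starting material
2 | 2,3,5-tri-O-(triethylsilyl)-D-arabinono-1,4-lactone | CC[Si](CC)(CC)OC[C@H]1OC(=O)[C@@H](O[Si](CC)(CC)CC)[C@@H]1O[Si](CC)(CC)CC | intermediate
3 | 2,3-di-O-(triethylsilyl)-D-arabinono-1,4-lactone with C5 as aldehyde | O=C[C@H]1OC(=O)[C@@H](O[Si](CC)(CC)CC)[C@@H]1O[Si](CC)(CC)CC | intermediate
4 | 6-deoxy-2,3-di-O-(triethylsilyl)hexono-1,4-lactone, D-arabino at C2–C4, C5 epimer mixture | CC(O)[C@H]1OC(=O)[C@@H](O[Si](CC)(CC)CC)[C@@H]1O[Si](CC)(CC)CC | intermediate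
5 | 6-deoxy-2,3-di-O-(triethylsilyl)-D-arabino-hex-5-ulosono-1,4-lactone | CC(=O)[C@H]1OC(=O)[C@@H](O[Si](CC)(CC)CC)[C@@H]1O[Si](CC)(CC)CC | intermediate
6 | 5-O-(tert-butyldimethylsilyl)-6-deoxy-2,3-di-O-(triethylsilyl)-D-arabino-hex-5-enono-1,4-lactone | C=C(O[Si](C)(C)C(C)(C)C)[C@H]1OC(=O)[C@@H](O[Si](CC)(CC)CC)[C@@H]1O[Si](CC)(CC)CC | intermediate
7 | (2Z)-2-ethylidene-5-[1-(tert-butyldimethylsilyloxy)ethenyl]-3,4-bis(triethylsilyloxy)oxolane, D-arabino, methyl syn to ring O | C=C(O[Si](C)(C)C(C)(C)C)[C@H]1O/C(=C\C)[C@@H](O[Si](CC)(CC)CC)[C@@H]1O[Si](CC)(CC)CC | intermediate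
8 | (2S,6R,7S)-4-(tert-butyldimethylsilyloxy)-2-methyl-6,7-bis(triethylsilyloxy)cyclohept-4-en-1-one | CC[Si](CC)(CC)O[C@@H]1C=C(O[Si](C)(C)C(C)(C)C)C[C@H](C)C(=O)[C@H]1O[Si](CC)(CC)CC | intermediate
9 | (S)-but-3-yn-2-ol | C#C[C@H](C)O | starting material
10 | (S)-but-3-yn-2-yl pivalate | C#C[C@H](C)OC(=O)C(C)(C)C | intermediate
11 | lithium acetylide of 10 | [Li]C#C[C@H](C)OC(=O)C(C)(C)C | intermediate (not isolated)
12 | C1 tertiary propargylic alcohol: 1α-OH, 1β-[(3S)-3-pivaloyloxybut-1-ynyl], 10α-Me, 5β-OTES, 6α-OTES, C7=C8 TBS enol ether | CC[Si](CC)(CC)O[C@@H]1C=C(O[Si](C)(C)C(C)(C)C)C[C@H](C)[C@@](O)(C#C[C@H](C)OC(=O)C(C)(C)C)[C@H]1O[Si](CC)(CC)CC | intermediate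
13 | C8 ketone with 7β-CH2CO2tBu (otherwise as 12) | CC[Si](CC)(CC)O[C@@H]1[C@@H](CC(=O)OC(C)(C)C)C(=O)C[C@H](C)[C@@](O)(C#C[C@H](C)OC(=O)C(C)(C)C)[C@H]1O[Si](CC)(CC)CC | intermediate
14 | 8β-alcohol of 13 | CC[Si](CC)(CC)O[C@@H]1[C@@H](CC(=O)OC(C)(C)C)[C@@H](O)C[C@H](C)[C@@](O)(C#C[C@H](C)OC(=O)C(C)(C)C)[C@H]1O[Si](CC)(CC)CC | intermediate
15 | 8β-OTIPS ether of 14 | CC[Si](CC)(CC)O[C@@H]1[C@@H](CC(=O)OC(C)(C)C)[C@@H](O[Si](C(C)C)(C(C)C)C(C)C)C[C@H](C)[C@@](O)(C#C[C@H](C)OC(=O)C(C)(C)C)[C@H]1O[Si](CC)(CC)CC | intermediate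
16 | Mannich base: C11 CH2NMe2 adduct of 15 (C11 epimers) | CC[Si](CC)(CC)O[C@@H]1[C@@H](C(CN(C)C)C(=O)OC(C)(C)C)[C@@H](O[Si](C(C)C)(C(C)C)C(C)C)C[C@H](C)[C@@](O)(C#C[C@H](C)OC(=O)C(C)(C)C)[C@H]1O[Si](CC)(CC)CC | intermediate (not isolated)
17 | trimethylammonium iodide of 16 | CC[Si](CC)(CC)O[C@@H]1[C@@H](C(C[N+](C)(C)C)C(=O)OC(C)(C)C)[C@@H](O[Si](C(C)C)(C(C)C)C(C)C)C[C@H](C)[C@@](O)(C#C[C@H](C)OC(=O)C(C)(C)C)[C@H]1O[Si](CC)(CC)CC.[I-] | intermediate (not isolated)
18 | C7 acrylate: 7β-[1-(tert-butoxycarbonyl)ethenyl], 8β-OTIPS, 1α-OH, 5β-OTES, 6α-OTES | CC[Si](CC)(CC)O[C@@H]1[C@@H](C(=C)C(=O)OC(C)(C)C)[C@@H](O[Si](C(C)C)(C(C)C)C(C)C)C[C@H](C)[C@@](O)(C#C[C@H](C)OC(=O)C(C)(C)C)[C@H]1O[Si](CC)(CC)CC | intermediate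
19 | hydroxy acid: 1α,5β,6α-triol with free acrylic acid on C7, 8β-OTIPS | O[C@@H]1[C@@H](C(=C)C(=O)O)[C@@H](O[Si](C(C)C)(C(C)C)C(C)C)C[C@H](C)[C@@](O)(C#C[C@H](C)OC(=O)C(C)(C)C)[C@H]1O | intermediate (not isolated)
20 | α-methylene 6α,12-lactone with free 1α-OH and 5β-OH, 8β-OTIPS, 1β-alkynyl pivalate | C=C1C(=O)O[C@@H]2[C@@H]1[C@@H](O[Si](C(C)C)(C(C)C)C(C)C)C[C@H](C)[C@@](O)(C#C[C@H](C)OC(=O)C(C)(C)C)[C@H]2O | intermediate
21 | 5β-angelate of 20 | C=C1C(=O)O[C@@H]2[C@@H]1[C@@H](O[Si](C(C)C)(C(C)C)C(C)C)C[C@H](C)[C@@](O)(C#C[C@H](C)OC(=O)C(C)(C)C)[C@H]2OC(=O)/C(C)=C\C | intermediate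
22 | 1α-OTES ether of 21 | C=C1C(=O)O[C@@H]2[C@@H]1[C@@H](O[Si](C(C)C)(C(C)C)C(C)C)C[C@H](C)[C@@](O[Si](CC)(CC)CC)(C#C[C@H](C)OC(=O)C(C)(C)C)[C@H]2OC(=O)/C(C)=C\C | intermediate
23 | (E)-enone: 1α-OTES, 8β-OTIPS bis-silyl ether of the target | C=C1C(=O)O[C@@H]2[C@@H]1[C@@H](O[Si](C(C)C)(C(C)C)C(C)C)C[C@H](C)[C@@](O[Si](CC)(CC)CC)(C(=O)/C=C/C)[C@H]2OC(=O)/C(C)=C\C | intermediate
24 | CNP0206014.2 | C=C1C(=O)O[C@@H]2[C@@H]1[C@@H](O)C[C@H](C)[C@@](O)(C(=O)/C=C/C)[C@H]2OC(=O)/C(C)=C\C | target

**Step count and risks**
Total step count: 18. Longest linear sequence: 17 (steps 1–7 and 9–18, from compound 1); step 8 is a one-step side branch.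

Steps most likely to fail:

Step 7 (key step). The rearrangement is slowed by the donor siloxy group on the central allyl carbon and by the strained bridged transition state. Prolonged heating can then let traces of acid move the exocyclic enol ether double bond into the ring or cleave the silyl enol ether before C9–C10 forms. Fallback, from 7 back to 8: treat 7 with triisobutylaluminium in CH2Cl2 at −78 °C to rt. The Lewis acid drives the same ring expansion at low temperature through an aluminium-bound, polarised pathway and reduces the resulting ketone in situ by β-hydride transfer, giving the C1 carbinol, 4-(tert-butyldimethylsilyloxy)-2-methyl-6,7-bis(triethylsilyloxy)cyclohept-4-en-1-ol F1 (epimers at C1). Dess–Martin periodinane then oxidises this alcohol to 8.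

Step 6. The low-valent titanium reagent may react incompletely with the α-silyloxy lactone, or the Lewis-acidic medium and work-up may hydrolyse or isomerise the two enol ethers, and the Z geometry may erode. Fallback, from 6 back to 7: add lithiated 2-(ethylsulfonyl)-1,3-benzothiazole (LiHMDS, THF, −78 °C) to the lactone carbonyl of 6 to give the lactol sulfone F2. DBU (THF, rt) then triggers Smiles rearrangement and loss of sulfur dioxide and benzothiazolone (Julia–Kocienski-type olefination of a lactone), giving 7 after separation of the Z isomer from any E isomer.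

Step 15. Acylation of the hindered C5–OH, flanked by the quaternary C1 and the lactone carbon C6, may be slow, and the activated angeloyl donor may isomerise Z to E under the forcing conditions, giving tiglate. Fallback, from 20 back to 21: esterify C5–OH with 2-(diphenoxyphosphoryl)propanoic acid (DCC, DMAP, CH2Cl2) to the C5 2-(diphenoxyphosphoryl)propanoate F3. A Z-selective Horner–Wadsworth–Emmons olefination (Ando variant: NaI, DBU, THF, −78 to 0 °C, acetaldehyde) then builds the angelate double bond on the substrate and gives 21.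

**Further compounds**
F1 | step 7 | 4-(tert-butyldimethylsilyloxy)-2-methyl-6,7-bis(triethylsilyloxy)cyclohept-4-en-1-ol (C1 epimers; other centres as in 8) | CC[Si](CC)(CC)O[C@@H]1C=C(O[Si](C)(C)C(C)(C)C)C[C@H](C)C(O)[C@H]1O[Si](CC)(CC)CC
F2 | step 6 | lactol sulfone: 2-hydroxy-2-[1-(1,3-benzothiazol-2-ylsulfonyl)ethyl] adduct of lactone 6 (new centres unassigned) | C=C(O[Si](C)(C)C(C)(C)C)[C@H]1OC(O)(C(C)S(=O)(=O)c2nc3ccccc3s2)[C@@H](O[Si](CC)(CC)CC)[C@@H]1O[Si](CC)(CC)CC
F3 | step 15 | C5 2-(diphenoxyphosphoryl)propanoate of 20 (phosphonate α-carbon as epimer mixture) | C=C1C(=O)O[C@@H]2[C@@H]1[C@@H](O[Si](C(C)C)(C(C)C)C(C)C)C[C@H](C)[C@@](O)(C#C[C@H](C)OC(=O)C(C)(C)C)[C@H]2OC(=O)C(C)P(=O)(Oc3ccccc3)Oc4ccccc4
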